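## The problem

Atoms are numbered along the formula as follows: C1=C2(C3) is the isopropenyl group on C4; C5 is the lactone methylene; C6 the spiro carbon; C7 the cyclopentanone methylene; C8 the ring-fusion CH; C9 (methyls C10, C11) the oxygen-bearing carbon; O12; C13 the γ-lactone carbonyl; C15 the quaternary carbon with methyl C16; C17 the ring ketone; C19 the δ-lactone carbonyl; O21; C22 the oxygen-bearing CH; C23 the side-chain ketone; C25–C27 its isopropyl group.

- Target 20 is a cyclopentanone (C6, C7, C8, C15, C17) joined spiro at C6 to a δ-lactone (C4, C5, C6, C19, O21, C22) and cis-fused across C8–C15 to a γ,γ-dimethyl-γ-lactone (C8, C9, O12, C13, C15).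
- There are five stereocentres: the quaternary pair C6 and C15 on either side of C17, the fusion carbon C8, and the cis pair C4/C22 on the δ-lactone.
- C15 dictates C8, because a five/five fusion can only close cis. C4 and C22 have to be made together.
- C6 must be matched to both groups: C7 syn to the C4–C2 bond, C19 syn to the C16 methyl. Being quaternary, it cannot be corrected by equilibration.
- Several groups do not survive rough treatment:
  - the isopropenyl group: protonation at C1 gives a tertiary cation next to oxygen nucleophiles;
  - C22–H once C23 is a ketone, since the cis lactone is probably the less stable epimer;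
  - the non-enolisable β-keto lactone, which alkoxide or hydroxide cleaves;
  - any free C13 acid, which would be a β-keto acid and would decarboxylate.
- The enabling feature is that C6 lies between the C17 and C19 carbonyls and is one methylene (C7) away from C8. C7, C8 and C9 form a 2-substituted allyl unit, so a π-allyl over these three atoms can be alkylated by C6 at C7. That closes the cyclopentanone at the spiro carbon and leaves C8=C9 ready to become the γ-lactone.

## Retrosynthesis

**C23 ketone and isopropenyl group (20 ⇒ 19 ⇒ 18).** The ketone is taken back to the carbinol 19, and 19 to the bromomethyl tetrahydrofuran 18, in which the C23 oxygen is bonded to C2 and C1 carries bromine. This bromoether hides the isopropenyl group and the C23 oxygen in one ring. Zinc reopens it regiospecifically, and a buffered oxidation finishes the synthesis. The alternative, a ketal at C23 with a free isopropenyl group, would put acid next to the alkene twice (lactonisation and ketal hydrolysis) and would expose C22–H to acid-catalysed enolisation. The forward steps only need a reductive β-elimination and a Dess–Martin oxidation.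

**γ-Lactone (18 ⇒ 17).** Cutting C9–O12 and the C8–H bond leads to the tetrasubstituted alkene C8=C9 and the C13 methyl ester of 17. No other cut is open, because an allyl unit over C7–C8–C9 necessarily leaves this alkene. The forward step is a Brønsted-acid lactonisation. It is acceptable here only because 17 contains no other alkene. C8 needs no separate control, since only the cis ring fusion can close.

**Spiro ring closure, the key cut (17 ⇒ 16).** Cutting C6–C7 opens the cyclopentanone to the acylated lactone 16, which carries a tertiary allylic benzoate at C9 and a terminal C7=C8 alkene. Against a cut at C6–C17 or C6–C19, this one joins two fragments of equal size by an ordinary acylation and makes the most hindered bond catalytically. The forward reaction must choose C7 over C9, carbon over oxygen, and one face of the C6 enolate. The last is the weak point and is handed to a chiral ligand.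

**Acylation (16 ⇒ 9 + 15).** Cutting C6–C17 gives the bromoether lactone 9 and the acid chloride 15. An aldol/oxidation pair would also serve but costs a step. C6 need not be controlled, because it becomes planar again in the key step.

**Lactone fragment (9 ⇒ 8 ⇒ 6 ⇒ 3 + 5).**
- Removing the bromoether gives hydroxy lactone 8.
- Opening the lactone and returning C23 to the ketone gives the ene adduct 6, via diol 7.
- Cutting C4–C22 in 6 is a carbonyl-ene disconnection to ester 3 and glyoxal 5. It creates both lactone stereocentres and the isopropenyl group in one step, which an aldol route would take five or six steps to do.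
- The forward ene reaction must give the anti adduct (OH on C22 anti to the C5 branch on C4 along the chain C23–C22–C4–C2), which is the cis lactone, with C22 of S configuration.
- 3 comes from 1 and 2 by a Johnson–Claisen rearrangement, and 5 from bromoketone 4.

**Acyl fragment (15 ⇒ 14 ⇒ 13 ⇒ 12 ⇒ 10 + 11).**
- The acid chloride comes from half-ester 14, and 14 from the prochiral diester 13 by enzymatic desymmetrisation, which sets C15.
- The leaving group is a tertiary benzoate placed directly on C9 of 12 by allylic acyloxylation. A free tertiary alcohol or alkoxide at C9 next to the malonate would lactonise onto C13, so none is ever generated; for the same reason a carbonate made from the alkoxide was not used.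
- Cutting C15–C8 in 12 gives methylmalonate 10 and alkyne 11, joined forward by indium-catalysed Markovnikov alkenylation. A tertiary propargylic alcohol or ester would ionise under the Lewis acid, which is why the oxygen is introduced afterwards.

## Roads not taken

**Alternative 1:** The cut is at C8–C9 and C15–C16 on a five-membered enone. Forward, a chiral copper catalyst would add an isopropenyl Grignard reagent to cyclopentenone ester A1, and the enolate would be methylated to give keto ester A2.
- Merits: both stereocentres of the γ-lactone region come from one catalytic operation on an achiral substrate. The isopropenyl group of A2 is the future C9, so its acid lactonisation can be done early, when no other alkene is present.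
- In these two respects it is better than the chosen plan, which needs an enzyme of uncertain sense for C15 and a masked alkene for the acid step.
- Weak points: A1 is a doubly activated, polymerisation-prone enone for which asymmetric alkenyl addition is less assured than for simple enones. More seriously, A2 leaves the real problem untouched: C5 and C19 must still be attached to the other α-carbon with the right sense at C6 and with the C4/C22 pair in place.
- What the chosen plan sets against it: 16 already contains every carbon, and the spiro centre is made in the ring closure itself.

**Alternative 2:** The cut is C6–C19. Forward, the ketone enolate of imidazolyl carbonate A3 would attack its own carbonate carbon and close the δ-lactone, giving ketal A4.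
- Merits: the acyl carbon is the incoming group. It would arrive on the exo face of the cis-fused bicycle. That is the natural configuration under pure substrate control.
- On C6 this road is more secure than the chosen one, which needs a chiral ligand to do what the substrate probably resists.
- Weak points: A3 presupposes a C5–C6 bond between the bicyclic ketone and a β-branched chiral electrophile, which is a poor alkylation. O-acylation to an enol carbonate competes. A4 still needs acid to remove a hindered ketal next to a free isopropenyl group and an epimerisable C22.
- What the chosen plan sets against it: convergence, a catalytic ring closure, and an acid-free unveiling of the alkene. Its fallback borrows this alternative's stereochemical logic.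

**Alternative 3:** The cut is C6–C17, made by migration. Forward, a boron Lewis acid would open the C6–O bond of epoxy ketone A5 and the acyl carbon C17 would shift from C19 to C6, giving formyl ketone A6.
- Merits: the shift is stereospecific (anti to the breaking C–O bond), so C6 follows from the epoxide face and no planar centre has to be discriminated at that stage. In intrinsic fidelity at C6 it is probably the best of the four.
- Weak points: A5 is as complex as the target, and the selectivity problem is only moved to the epoxidation. The Lewis acid meets an isopropenyl group and a silyl ether, and hydride shift competes. Three further steps follow (aldehyde oxidation beside the alkene, desilylation, lactonisation) through a deformylation-prone β-keto aldehyde.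
- What the chosen plan sets against it: it is several steps shorter and convergent, and accepts in exchange a ligand-controlled step.

Key step: step 11

Remark on the chemistry: C23 in 7–9 and 16–19 is drawn as the chelation-control epimer, and the ether carbon C2 of 9 and 16–18 is left undefined (either epimer should react alike). Both centres disappear in steps 13 and 14.

## Route

Step 1
Reactants: 1 2-methylbut-3-en-2-ol; 2 triethyl orthoacetate
Product: 3 ethyl 5-methylhex-4-enoate
Conditions: EtCO2H (cat.), 140 °C, distil off EtOH
Reagents that add atoms: none
Why: Johnson–Claisen rearrangement; the mixed ketene acetal of the tertiary allylic alcohol rearranges [3,3] to the γ,δ-unsaturated ester with the trisubstituted alkene, and no stereocentre is formed.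

Step 2
Reactants: 4 1-bromo-3-methylbutan-2-one
Product: 5 3-methyl-2-oxobutanal
Conditions: DMSO, NaHCO3, 60 °C; distil from P2O5 before use
Reagents that add atoms: dimethyl sulfoxide, CS(C)=O
Why: Kornblum oxidation; DMSO displaces the activated primary bromide and the alkoxysulfonium salt collapses to the aldehyde, which fixes the glyoxal regiochemistry without a selectivity question.

Step 3
Reactants: 3 ethyl 5-methylhex-4-enoate; 5 3-methyl-2-oxobutanal
Product: 6 ethyl (4S,5S)-5-hydroxy-7-methyl-6-oxo-4-(prop-1-en-2-yl)octanoate
Conditions: [Cu((S,S)-t-Bu-box)](SbF6)2 (10 mol%), CH2Cl2, 0 °C → rt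
Reagents that add atoms: none
Why: Catalytic asymmetric carbonyl-ene reaction of a 1,2-dicarbonyl enophile; the glyoxal chelates divalent copper through both carbonyl oxygens, C4 of the alkene bonds to the aldehyde carbon and a methyl hydrogen passes to oxygen, which creates the isopropenyl group. The ligand should select the aldehyde face (C22 S, as for glyoxylate with this catalyst), and an exo arrangement of the chelate, with the C5 chain turned away from it, should give the anti adduct and so set C4.

Step 4
Reactants: 6 ethyl (4S,5S)-5-hydroxy-7-methyl-6-oxo-4-(prop-1-en-2-yl)octanoate
Product: 8 (5S,6S)-6-[(1R)-1-hydroxy-2-methylpropyl]-5-(prop-1-en-2-yl)oxan-2-one, via anti diol ester 7 (not isolated)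
Conditions: Zn(BH4)2, Et2O, −20 °C; aq. NH4Cl; then PPTS (cat.), PhMe, 60 °C
Reagents that add atoms: none
Why: Chelation-controlled (Cram chelate) reduction of the α-hydroxy ketone should give the anti diol, and the C22 hydroxyl then closes the six-membered lactone in preference to the seven-membered one. Reducing first removes the epimerisable α-ketol before any acid is used, and the C23 centre is temporary.

Step 5
Reactants: 8 (5S,6S)-6-[(1R)-1-hydroxy-2-methylpropyl]-5-(prop-1-en-2-yl)oxan-2-one
Product: 9 (4aR,7R,7aS)-5-(bromomethyl)-5-methyl-7-(propan-2-yl)hexahydro-2H-furo[3,4-b]pyran-2-one (cis-fused; epimers at the bromomethyl-bearing carbon)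
Conditions: NBS, CH2Cl2, 0 °C, dark
Reagents that add atoms: N-bromosuccinimide, O=C1CCC(=O)N1Br
Why: Bromoetherification, 5-exo and Markovnikov; the C23 hydroxyl opens the bromonium ion at C2. Only the cis C4/C22 arrangement can close this cis-fused ring, so the step also removes any trans lactone, and it masks the alkene and the C23 oxygen together.

Step 6
Reactants: 10 dimethyl 2-methylpropanedioate; 11 3-methylbut-1-yne
Product: 12 dimethyl 2-methyl-2-(3-methylbut-1-en-2-yl)propanedioate
Conditions: In(OTf)3 (10 mol%), Et3N (10 mol%), PhMe, 120 °C, sealed tube
Reagents that add atoms: none
Why: Indium-catalysed alkenylation of an active methine (intermolecular Conia-ene type); the indium enolate adds across the terminal alkyne with C–C bond formation at the internal carbon, giving the 1,1-disubstituted alkene and the still achiral quaternary C15.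

Step 7
Reactants: 12 dimethyl 2-methyl-2-(3-methylbut-1-en-2-yl)propanedioate
Product: 13 dimethyl 2-[3-(benzoyloxy)-3-methylbut-1-en-2-yl]-2-methylpropanedioate
Conditions: CuBr (10 mol%), PhCO3t-Bu (2 equiv), MeCN–PhH, 70 °C
Reagents that add atoms: tert-butyl perbenzoate, CC(C)(C)OOC(=O)c1ccccc1
Why: Kharasch–Sosnovsky allylic acyloxylation; the tert-butoxyl radical removes the only allylic hydrogen (C9–H) and copper delivers benzoate to the substituted terminus with the terminal alkene retained. The leaving group is thus installed without a free C9 alcohol, which would lactonise onto the malonate.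

Step 8
Reactants: 13 dimethyl 2-[3-(benzoyloxy)-3-methylbut-1-en-2-yl]-2-methylpropanedioate
Product: 14 (2R)-4-(benzoyloxy)-2-(methoxycarbonyl)-2,4-dimethyl-3-methylidenepentanoic acid
Conditions: pig liver esterase, phosphate buffer pH 7.5–DMSO (9:1), 25 °C, pH-stat (1 M NaOH); then 1 M HCl to pH 2
Reagents that add atoms: water, O
Why: Enzymatic desymmetrisation of a prochiral α,α-disubstituted malonate; hydrolysis of one enantiotopic methyl ester sets C15, and the hindered tertiary benzoate should not be a substrate. The sense and level of selectivity have to be established and are treated as a risk below.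

Step 9
Reactants: 14 (2R)-4-(benzoyloxy)-2-(methoxycarbonyl)-2,4-dimethyl-3-methylidenepentanoic acid
Product: 15 methyl (2S)-4-(benzoyloxy)-2-(chlorocarbonyl)-2,4-dimethyl-3-methylidenepentanoate
Conditions: 1-chloro-N,N,2-trimethylprop-1-en-1-amine, CH2Cl2, 0 °C → rt; used crude
Reagents that add atoms: 1-chloro-N,N,2-trimethylprop-1-en-1-amine, CC(C)=C(Cl)N(C)C
Why: Ghosez chlorination under neutral conditions spares the tertiary allylic benzoate, and with no α-hydrogen there is no ketene pathway. The descriptor changes from R to S only because the ligand priorities change.

Step 10
Reactants: 9 the bromoether lactone; 15 methyl (2S)-4-(benzoyloxy)-2-(chlorocarbonyl)-2,4-dimethyl-3-methylidenepentanoate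
Product: 16 C6-acylated bromoether lactone [9 bearing at C6 the (2R)-4-(benzoyloxy)-2-(methoxycarbonyl)-2,4-dimethyl-3-methylidenepentanoyl group; both C6 epimers, partly enolised]
Conditions: 9, LiN(SiMe3)2 (2.1 equiv), THF, −78 °C; then 15, −78 → −40 °C; AcOH, −78 °C
Reagents that add atoms: none
Why: Crossed Claisen C-acylation of a lithium lactone enolate by an acid chloride; the second equivalent of base removes the acidic C6–H of the product and protects it from further attack. C6 is left uncontrolled because the next step makes it planar, and the cold quench should prevent uncatalysed displacement of the benzoate.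

Step 11
Reactants: 16 the C6-acylated bromoether lactone
Product: 17 spiro keto ester [cyclopentanone spiro-fused at C6 to the bromoether lactone, propan-2-ylidene at C8, methyl and methoxycarbonyl on C15; 6R,15R; C7 syn to the C4–C2 bond]
Conditions: Pd2(dba)3·CHCl3 (2.5 mol%), (R,R)-DACH-phenyl Trost ligand (7.5 mol%), Cs2CO3 (1.2 equiv), CH2Cl2, 0 °C → rt
Reagents that add atoms: none
Why: Zerovalent palladium binds the terminal C7=C8 alkene and expels benzoate from C9 to give a π-allyl over C7, C8 and C9, while Cs2CO3 turns the β-keto lactone into its enolate. The enolate carbon C6 attacks the unsubstituted terminus C7 on the allyl face opposite the metal, forming C6–C7 and leaving C8=C9 as an isopropylidene group. The closest known reaction type is the intramolecular Tsuji–Trost alkylation of β-dicarbonyl compounds in its asymmetric form with diaminocyclohexane-derived bisphosphine ligands. The ring formed is five-membered (C6, C7, C8, C15, C17) and closes as in trimethylenemethane-type methylenecyclopentane annulations: the tether sits on the central allyl carbon, the nucleophile bonds to a terminus and the alkene ends exocyclic. Attack at C9 would join two quaternary carbons and is blocked by the gem-dimethyl group, and any O-alkylated allyl enol ether is re-ionised by palladium, so the C-alkylated ketone is the sink. C6 is the only new stereocentre and is set by which enolate face meets C7. C4 and C22 lie on the far edge of the lactone, and a half-chair model suggests a modest preference for the unwanted face, so the chiral pocket of the ligand has to be the controlling element, as in asymmetric allylations of cyclic β-keto esters. C15 was fixed in step 8 and cannot epimerise.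

Step 12
Reactants: 17 the spiro keto ester
Product: 18 bromoether bis-lactone [17 with the cis-fused γ-lactone C9–O12–C13 closed and H on C8; 8R,15R; C6 geometry unchanged]
Conditions: TfOH (2 equiv), CH2Cl2, −20 → 0 °C; then aq. NaHCO3
Reagents that add atoms: water, O
Why: Brønsted-acid lactonisation of a β,γ-unsaturated ester; protonation at C8 gives the tertiary C9 cation, which the C13 ester carbonyl captures, and the methoxy-lactonium ion is hydrolysed on work-up. Only the cation with H on C8 cis to the C16 methyl can close the five/five system and the other reverts to alkene, so C8 is set by C15. The substrate has no other alkene, no ketal and no enolisable stereocentre.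

Step 13
Reactants: 18 the bromoether bis-lactone
Product: 19 (23R)-carbinol of the target [20 with CH(OH) at C23]
Conditions: Zn dust (activated), AcOH–THF, 50 °C
Reagents that add atoms: none
Why: Boord-type reductive β-elimination; zinc inserts into the primary C–Br bond and the β-alkoxide leaves, which regenerates C1=C2 regiospecifically and frees the C23 hydroxyl. No acid strong enough to protonate the new alkene is present, and the C2 centre is erased.

Step 14
Reactants: 19 the (23R)-carbinol
Product: 20 target compound CNP0216954.2
Conditions: Dess–Martin periodinane, NaHCO3, CH2Cl2, 0 °C → rt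
Reagents that add atoms: none
Why: Dess–Martin oxidation of the hindered secondary alcohol under buffered, non-enolising conditions, so the cis C22 centre next to the new ketone should be kept; the alkene and both lactones are inert.

## Compound list

1 | 2-methylbut-3-en-2-ol | CC(C)(O)C=C | starting material
2 | triethyl orthoacetate | CCOC(C)(OCC)OCC | starting material
3 | ethyl 5-methylhex-4-enoate | CCOC(=O)CCC=C(C)C | intermediate
4 | 1-bromo-3-methylbutan-2-one | CC(C)C(=O)CBr | starting material
5 | 3-methyl-2-oxobutanal | CC(C)C(=O)C=O | intermediate
6 | ethyl (4S,5S)-5-hydroxy-7-methyl-6-oxo-4-(prop-1-en-2-yl)octanoate | C=C(C)[C@@H]([C@H](O)C(=O)C(C)C)CCC(=O)OCC | intermediate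
7 | ethyl (4S,5S,6R)-5,6-dihydroxy-7-methyl-4-(prop-1-en-2-yl)octanoate | C=C(C)[C@@H]([C@H](O)[C@H](O)C(C)C)CCC(=O)OCC | intermediate (not isolated)
8 | (5S,6S)-6-[(1R)-1-hydroxy-2-methylpropyl]-5-(prop-1-en-2-yl)oxan-2-one | C=C(C)[C@@H]1CCC(=O)O[C@@H]1[C@H](O)C(C)C | intermediate
9 | (4aR,7R,7aS)-5-(bromomethyl)-5-methyl-7-(propan-2-yl)hexahydro-2H-furo[3,4-b]pyran-2-one, cis-fused, epimers at the bromomethyl-bearing carbon | CC(C)[C@H]1OC(C)(CBr)[C@@H]2CCC(=O)O[C@H]12 | intermediate
10 | dimethyl 2-methylpropanedioate | COC(=O)C(C)C(=O)OC | starting material
11 | 3-methylbut-1-yne | CC(C)C#C | starting material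
12 | dimethyl 2-methyl-2-(3-methylbut-1-en-2-yl)propanedioate | COC(=O)C(C)(C(=O)OC)C(=C)C(C)C | intermediate
13 | dimethyl 2-[3-(benzoyloxy)-3-methylbut-1-en-2-yl]-2-methylpropanedioate | COC(=O)C(C)(C(=O)OC)C(=C)C(C)(C)OC(=O)c1ccccc1 | intermediate
14 | (2R)-4-(benzoyloxy)-2-(methoxycarbonyl)-2,4-dimethyl-3-methylidenepentanoic acid | COC(=O)[C@@](C)(C(=O)O)C(=C)C(C)(C)OC(=O)c1ccccc1 | intermediate
15 | methyl (2S)-4-(benzoyloxy)-2-(chlorocarbonyl)-2,4-dimethyl-3-methylidenepentanoate | COC(=O)[C@@](C)(C(=O)Cl)C(=C)C(C)(C)OC(=O)c1ccccc1 | intermediate
16 | bromoether lactone 9 acylated at C6 by the (2R)-4-(benzoyloxy)-2-(methoxycarbonyl)-2,4-dimethyl-3-methylidenepentanoyl group (C6 epimers) | CC(C)[C@H]1OC(C)(CBr)[C@@H]2CC(C(=O)[C@](C)(C(=O)OC)C(=C)C(C)(C)OC(=O)c3ccccc3)C(=O)O[C@H]12 | intermediate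
17 | spiro keto ester: cyclopentanone spiro at C6 (R) to the bromoether lactone, propan-2-ylidene at C8, methyl and methoxycarbonyl on C15 (R) | CC(C)[C@H]1OC(C)(CBr)[C@@H]2C[C@]3(CC(=C(C)C)[C@@](C)(C(=O)OC)C3=O)C(=O)O[C@H]12 | intermediate
18 | bromoether bis-lactone: 17 with the cis-fused γ,γ-dimethyl-γ-lactone closed (8R,15R) | CC(C)[C@H]1OC(C)(CBr)[C@@H]2C[C@]3(C[C@H]4C(C)(C)OC(=O)[C@@]4(C)C3=O)C(=O)O[C@H]12 | intermediate
19 | (23R)-carbinol of the target (isopropenyl restored, CH(OH) at C23) | C=C(C)[C@@H]1C[C@]2(C[C@H]3C(C)(C)OC(=O)[C@@]3(C)C2=O)C(=O)O[C@@H]1[C@H](O)C(C)C | intermediate
20 | CNP0216954.2 (4S,6R,8R,15R,22S in the numbering used here) | C=C(C)[C@@H]1C[C@]2(C[C@H]3C(C)(C)OC(=O)[C@@]3(C)C2=O)C(=O)O[C@@H]1C(=O)C(C)C | target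

## Step count and least certain steps

Total: 14 steps. Longest linear sequence: 9 steps (1, 3, 4, 5, 10, 11, 12, 13, 14); the acid branch (6, 7, 8, 9, then 10–14) is equally long.

**Step 11 (key step).** The facial discrimination at the C6 enolate may be too low or in the wrong sense, because the lactone's own preference (axial entry of C7 anti to the C4 substituent) probably opposes what the ligand must impose. β-Hydride loss from the gem-dimethyl π-allyl to a diene can also compete. The antipodal ligand is the first variable to try. The fallback changes the order of bond formation so that the substrate preference works for the target. It sets out from 9 and 12 and returns at 17. Radical bromination of 12 (NBS, AIBN) would give dimethyl 2-(1-bromo-3-methylbut-2-en-2-yl)-2-methylpropanedioate F1. The lithium enolate of 9 would be alkylated by F1 to give the C6-allylated lactone F2. Treatment of F2 with LiN(SiMe3)2 would then close the cyclopentanone by a Dieckmann-type acylation to 17. Here the acyl carbon C17 is the incoming group and should enter anti to the C4 substituent, which leaves C7 syn. C15 would then be set by which diastereotopic ester reacts; any C15 epimer would be separated.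

**Step 3.** Insufficient diastereo- or enantioselection may result, since the trisubstituted alkene is a more demanding ene partner than a 1,1-disubstituted one. Glyoxal hydrate may also deactivate the catalyst. The fallback gives up asymmetric catalysis. It sets out from 3 and 5 and returns at 8. A SnCl4-promoted ene reaction (CH2Cl2, −78 °C), which is anti-selective through the same chelate, would give racemic adduct F3. The conditions of step 4 would take F3 through racemic diol F4 to racemic hydroxy lactone F5, and F5 would be resolved by preparative chromatography on a chiral stationary phase to give 8.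

**Step 7.** Hydrogen abstraction may be slow with the alkene as limiting reagent, and benzoate may be delivered in part to the primary terminus. The fallback separates the two events. It sets out from 12 and returns at 13. Bromination as above gives the allylic bromide F1, and silver-assisted substitution (AgO2CPh, PhH) should deliver benzoate mainly to the tertiary terminus of the allyl cation to give 13. The primary isomer F6 would be removed by chromatography.

**Step 8.** Hydrolysis of this hindered diester may be slow, poorly selective or of the wrong sense. The fallback replaces the enzyme by resolution. It sets out from 13 and returns at 14. Monohydrolysis with KOH (1 equiv, MeOH–H2O) would give racemic half-ester F7. Crystallisation with 1-phenylethylamine (whichever enantiomer gives the less soluble salt of the 2R acid) would give salt F8, and acidification would return 14.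

**Step 12.** Under strong acid the bromoether may reopen reversibly and pass bromonium to the C8=C9 alkene, or the alkene may isomerise into the ring without closing. The fallback avoids protic acid. It sets out from 17 and returns at 18. Iodolactonisation (N-iodosuccinimide, MeCN, 0 °C, the ester losing its methyl group) would give the C8-iodo bis-lactone F9. Its tertiary C–I bond would then be reduced selectively in the presence of the primary C–Br bond (Bu3SnH, Et3B, air, PhMe, −40 °C); the ring fusion forces hydrogen onto C8 cis to the C16 methyl.

## Further compounds

F1 | step 11 | dimethyl 2-(1-bromo-3-methylbut-2-en-2-yl)-2-methylpropanedioate | COC(=O)C(C)(C(=O)OC)C(CBr)=C(C)C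
F2 | step 11 | bromoether lactone 9 bearing at C6 the 2-(1,3-dimethoxy-2-methyl-1,3-dioxopropan-2-yl)-3-methylbut-2-en-1-yl group (C6 epimers) | CC(C)[C@H]1OC(C)(CBr)[C@@H]2CC(CC(=C(C)C)C(C)(C(=O)OC)C(=O)OC)C(=O)O[C@H]12
F3 | step 3 | racemic ethyl (4S*,5S*)-5-hydroxy-7-methyl-6-oxo-4-(prop-1-en-2-yl)octanoate (one enantiomer drawn) | C=C(C)[C@@H]([C@H](O)C(=O)C(C)C)CCC(=O)OCC
F4 | step 3 | racemic ethyl (4S*,5S*,6R*)-5,6-dihydroxy-7-methyl-4-(prop-1-en-2-yl)octanoate (one enantiomer drawn) | C=C(C)[C@@H]([C@H](O)[C@H](O)C(C)C)CCC(=O)OCC
F5 | step 3 | racemic (5S*,6S*)-6-[(1R*)-1-hydroxy-2-methylpropyl]-5-(prop-1-en-2-yl)oxan-2-one (one enantiomer drawn) | C=C(C)[C@@H]1CCC(=O)O[C@@H]1[C@H](O)C(C)C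
F6 | step 7 | dimethyl 2-[1-(benzoyloxy)-3-methylbut-2-en-2-yl]-2-methylpropanedioate | COC(=O)C(C)(C(=O)OC)C(COC(=O)c1ccccc1)=C(C)C
F7 | step 8 | racemic 4-(benzoyloxy)-2-(methoxycarbonyl)-2,4-dimethyl-3-methylidenepentanoic acid | COC(=O)C(C)(C(=O)O)C(=C)C(C)(C)OC(=O)c1ccccc1
F8 | step 8 | 1-phenylethylammonium (2R)-4-(benzoyloxy)-2-(methoxycarbonyl)-2,4-dimethyl-3-methylidenepentanoate (hand of the amine not drawn) | CC([NH3+])c1ccccc1.COC(=O)[C@@](C)(C(=O)[O-])C(=C)C(C)(C)OC(=O)c1ccccc1
F9 | step 12 | C8-iodo analogue of bis-lactone 18 (iodine at the ring-fusion carbon C8, γ-lactone cis-fused) | CC(C)[C@H]1OC(C)(CBr)[C@@H]2C[C@]3(C[C@@]4(I)C(C)(C)OC(=O)[C@@]4(C)C3=O)C(=O)O[C@H]12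
A1 | alternative 1 | methyl 5-oxocyclopent-1-ene-1-carboxylate | COC(=O)C1=CCCC1=O
A2 | alternative 1 | methyl (1R,2S)-1-methyl-5-oxo-2-(prop-1-en-2-yl)cyclopentane-1-carboxylate | C1C[C@@H](C(C)=C)[C@@](C)(C(=O)OC)C1=O
A3 | alternative 2 | bicyclic keto lactone carrying at C6 the side chain with an imidazole-1-carbonyloxy group on C22 and a dimethyl ketal at C23 (C6 epimers) | C=C(C)[C@H](CC1C[C@H]2C(C)(C)OC(=O)[C@@]2(C)C1=O)[C@H](OC(=O)n1ccnc1)C(OC)(OC)C(C)C
A4 | alternative 2 | C23 dimethyl ketal of the target | C=C(C)[C@@H]1C[C@]2(C[C@H]3C(C)(C)OC(=O)[C@@]3(C)C2=O)C(=O)O[C@@H]1C(OC)(OC)C(C)C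
A5 | alternative 3 | cis-fused C6–C19 epoxy cyclohexanone carrying the γ-lactone and the silylated side chain | C=C(C)[C@H](C[C@]12O[C@H]1C(=O)[C@]1(C)C(=O)OC(C)(C)[C@@H]1C2)[C@H](O[Si](C)(C)C(C)(C)C)C(=O)C(C)C
A6 | alternative 3 | 2-formylcyclopentanone with quaternary C6, C19 as aldehyde, C22 as tert-butyldimethylsilyl ether | C=C(C)[C@@H]([C@H](O[Si](C)(C)C(C)(C)C)C(=O)C(C)C)C[C@]1(C[C@H]2C(C)(C)OC(=O)[C@@]2(C)C1=O)C=O
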